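**Strategy**

The diosphenol of ring B is the enol of an 8,9-dione, so C8 and C9 are adjacent ring B carbons at carbonyl level; the route disconnects the C8–C9 bond. In one operation, sodium/TMSCl acyloin coupling of a ring A 1,6-diester joins the two ester carbons and closes ring B as its 8,9-bis(silyl) enediol. The precursor is a cyclohexane carrying C3-OTBS, the cis C4/C5 methyls, a C5 propanoate arm and a C10 ester, made from an (R)-4-silyloxy enone by anti cuprate addition and anti allylation. Oxidation, acetone aldol–dehydration at C7 and late acylation with a preformed Z,Z side-chain acid finish the target.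

Key step: step 10

Remark on numbering: the eremophilane numbering of the target is used for all intermediates (ring A = C1–C5 and C10; ring B = C5–C10; C3 carries the ester oxygen, C4 and C5 the methyls, C7 the isopropylidene, C8 the ketone, C9 the enol OH).

Assumption: C10 in compounds 9–13 is formed as a mixture of epimers and is left undefined in the SMILES, because step 11 makes it sp2; both epimers can cyclise in step 10.

**Route**

Step 1
Reactants: 1 4-[(tert-butyldimethylsilyl)oxy]cyclohexan-1-one
Product: 2 (R)-tert-butyldimethyl{[4-(trimethylsilyloxy)cyclohex-3-en-1-yl]oxy}silane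
Conditions: (S,S)-LiN[CH(CH3)Ph]2 (from the amine and n-BuLi), TMSCl present from the start, THF, −100 → −78 °C
Reagents that add atoms: chlorotrimethylsilane, C[Si](C)(C)Cl
Why: Enantioselective deprotonation (chiral lithium amide desymmetrisation of a 4-substituted cyclohexanone with internal silyl quench): the C2-symmetric amide removes one of the two enantiotopic axial α-protons, which makes the carbinol carbon (future C3) stereogenic with R configuration; by analogy with 4-alkylcyclohexanones the S,S amide is expected to give this sense, and its antipode is equally available.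

Step 2
Reactants: 2 (R)-tert-butyldimethyl{[4-(trimethylsilyloxy)cyclohex-3-en-1-yl]oxy}silane
Product: 3 (R)-4-[(tert-butyldimethylsilyl)oxy]cyclohex-2-en-1-one
Conditions: Pd(OAc)2 (10 mol %), O2 (1 atm), DMSO, rt
Reagents that add atoms: none
Why: Saegusa–Ito oxidation (palladation of the silyl enol ether, then β-hydride elimination) places the double bond between the future C5 and C4 and leaves the C3 stereocentre untouched.

Step 3
Reactants: 3 (R)-4-[(tert-butyldimethylsilyl)oxy]cyclohex-2-en-1-one
Product: 4 (R)-4-[(tert-butyldimethylsilyl)oxy]-2-iodocyclohex-2-en-1-one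
Conditions: I2, pyridine, CH2Cl2, 0 °C → rt
Reagents that add atoms: iodine, II
Why: α-Iodination of an enone by the pyridine addition–iodination–elimination sequence is specific for the α-carbon (future C5) and does not involve the silyloxy-bearing carbon.

Step 4
Reactants: 4 (R)-4-[(tert-butyldimethylsilyl)oxy]-2-iodocyclohex-2-en-1-one
Product: 5 (R)-4-[(tert-butyldimethylsilyl)oxy]-2-methylcyclohex-2-en-1-one
Conditions: MeZnCl, Pd(PPh3)4 (5 mol %), THF, rt
Reagents that add atoms: methylzinc chloride, C[Zn]Cl
Why: Negishi coupling of the sp2 C–I bond installs the future C5 methyl under non-basic conditions; the organozinc does not add to the enone or eliminate the γ-silyloxy group.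

Step 5
Reactants: 5 (R)-4-[(tert-butyldimethylsilyl)oxy]-2-methylcyclohex-2-en-1-one
Product: 7 (2R,3R,4R)-2-allyl-4-[(tert-butyldimethylsilyl)oxy]-2,3-dimethylcyclohexan-1-one, via lithium enolate 6 (not isolated)
Conditions: Me2CuLi (from CuI and 2 MeLi), Et2O, −78 → −20 °C; then allyl bromide, DMPU–THF, −78 °C → rt
Reagents that add atoms: lithium dimethylcuprate, [Li+].C[Cu-]C; allyl bromide, C=CCBr
Why: Tandem conjugate addition–enolate alkylation: the cuprate adds to C4 anti to the γ-silyloxy group (C4 methyl trans to C3–O), and the regiodefined tetrasubstituted enolate is allylated anti to the new C4 methyl, which A(1,2) strain with the C5 methyl holds pseudoaxial, so the C5 quaternary centre forms with the two methyls cis.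

Step 6
Reactants: 7 (2R,3R,4R)-2-allyl-4-[(tert-butyldimethylsilyl)oxy]-2,3-dimethylcyclohexan-1-one
Product: 8 tert-butyl{[(1R,2R,3R)-3-allyl-2,3-dimethyl-4-methylidenecyclohexyl]oxy}dimethylsilane
Conditions: Ph3PCH3Br, KOtBu, toluene, 90 °C
Reagents that add atoms: methylenetriphenylphosphorane (made in the flask), C=P(c1ccccc1)(c1ccccc1)c1ccccc1
Why: Wittig methylenation under the salt-free, hot conditions used for α-quaternary ketones supplies C9; the α-carbon C5 is quaternary and cannot epimerise.

Step 7
Reactants: 8 tert-butyl{[(1R,2R,3R)-3-allyl-2,3-dimethyl-4-methylidenecyclohexyl]oxy}dimethylsilane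
Product: 9 3-[5-(tert-butyldimethylsilyloxy)-2-(hydroxymethyl)-1,6-dimethylcyclohexyl]propan-1-ol (C10 epimers)
Conditions: 9-BBN (3 equiv), THF, 0 → 65 °C; then NaOH, H2O2, 0 °C → rt
Reagents that add atoms: hydrogen peroxide, OO
Why: Anti-Markovnikov hydroboration–oxidation of the monosubstituted and the 1,1-disubstituted alkene in one operation puts oxygen on the terminal carbons C8 and C9; the C10 configuration created here is of no consequence.

Step 8
Reactants: 9 3-[5-(tert-butyldimethylsilyloxy)-2-(hydroxymethyl)-1,6-dimethylcyclohexyl]propan-1-ol (C10 epimers)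
Product: 10 3-[2-carboxy-5-(tert-butyldimethylsilyloxy)-1,6-dimethylcyclohexyl]propanoic acid (C10 epimers)
Conditions: TEMPO (cat.), NaClO2, NaOCl (cat.), MeCN–phosphate buffer (pH 6.7), 35 °C
Reagents that add atoms: sodium chlorite, [Na+].[O-]Cl=O
Why: Oxoammonium/chlorite oxidation takes both primary alcohols to carboxylic acids at near-neutral pH, which the secondary TBS ether tolerates.

Step 9
Reactants: 10 3-[2-carboxy-5-(tert-butyldimethylsilyloxy)-1,6-dimethylcyclohexyl]propanoic acid (C10 epimers)
Product: 11 methyl 4-(tert-butyldimethylsilyloxy)-2-(3-methoxy-3-oxopropyl)-2,3-dimethylcyclohexane-1-carboxylate (C10 epimers)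
Conditions: MeI, K2CO3, DMF, rt
Reagents that add atoms: iodomethane, CI
Why: SN2 O-methylation of the dicarboxylate gives the 1,6-diester without acid or heat.

Step 10
Reactants: 11 methyl 4-(tert-butyldimethylsilyloxy)-2-(3-methoxy-3-oxopropyl)-2,3-dimethylcyclohexane-1-carboxylate (C10 epimers)
Product: 12 tert-butyl{[1,8a-dimethyl-5,6-bis(trimethylsilyloxy)-1,2,3,4,4a,7,8,8a-octahydronaphthalen-2-yl]oxy}dimethylsilane (3-silyloxy-4,5-dimethyl-8,9-bis(trimethylsilyloxy)octal-8-ene in target numbering; C10 epimers)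
Conditions: Na dispersion (4.4 equiv), TMSCl (5 equiv), toluene, reflux; 11 added slowly under argon
Reagents that add atoms: chlorotrimethylsilane, C[Si](C)(C)Cl
Why: Sodium transfers an electron to each ester; the C8 and C9 ketyl radical anions couple, two methoxides leave to give the 8,9-dione, and two further electrons give the enediolate, which TMSCl silylates on both oxygens while also removing methoxide as MeOSiMe3. The closest known reaction is the Rühlmann (TMSCl-trapped) acyloin condensation of adipate-type diesters to 1,2-bis(trimethylsilyloxy)cyclohexenes. Ring B closes in a 6-exo-trig sense, the C8 ketyl attacking the C9 carbonyl carbon, which joins C5–C6–C7–C8 to C9–C10 as a six-membered carbocycle with either ring-fusion geometry. No stereocentre is created: C8 and C9 become sp2, and the two C10 epimers converge in step 11. The step needs reductive C–C coupling to win over methoxide-driven Dieckmann closure to five-membered β-keto esters (C7 onto C9, or C10 onto C8) and over ester reduction; the aprotic medium and the TMSCl trap secure this, and the TBS ether and saturated ring A offer nothing reducible.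

Step 11
Reactants: 12 tert-butyl{[1,8a-dimethyl-5,6-bis(trimethylsilyloxy)-1,2,3,4,4a,7,8,8a-octahydronaphthalen-2-yl]oxy}dimethylsilane (C10 epimers)
Product: 14 (4aR,5R,6R)-6-(tert-butyldimethylsilyloxy)-1-hydroxy-4a,5-dimethyl-4,4a,5,6,7,8-hexahydronaphthalen-2(3H)-one, via acyloin 13 (not isolated)
Conditions: MeOH, PPTS (cat.), rt, argon; concentrate; Dess–Martin periodinane, CH2Cl2, 0 °C → rt
Reagents that add atoms: none
Why: The bis-silyl enediol is at the acyloin (α-hydroxy ketone) level, so methanolysis of the two TMS enol ethers is followed by a two-electron alcohol oxidation to the 8,9-dione, which should enolise toward C10 to the more substituted, conjugated diosphenol and thereby erase the C10 stereocentre.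

Step 12
Reactants: 14 (4aR,5R,6R)-6-(tert-butyldimethylsilyloxy)-1-hydroxy-4a,5-dimethyl-4,4a,5,6,7,8-hexahydronaphthalen-2(3H)-one
Product: 15 (4aR,5R,6R)-6-(tert-butyldimethylsilyloxy)-1-(methoxymethoxy)-4a,5-dimethyl-4,4a,5,6,7,8-hexahydronaphthalen-2(3H)-one
Conditions: MOMCl, iPr2NEt, CH2Cl2, 0 °C → rt
Reagents that add atoms: chloromethyl methyl ether, COCCl
Why: O-Alkylation of the acidic enol with a hard electrophile masks O9 as an acetal that resists amide bases, fluoride and acylation and is orthogonal to the C3 silyl ether.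

Step 13
Reactants: 15 (4aR,5R,6R)-6-(tert-butyldimethylsilyloxy)-1-(methoxymethoxy)-4a,5-dimethyl-4,4a,5,6,7,8-hexahydronaphthalen-2(3H)-one
Product: 16 (4aR,5R,6R)-6-(tert-butyldimethylsilyloxy)-3-(2-hydroxypropan-2-yl)-1-(methoxymethoxy)-4a,5-dimethyl-4,4a,5,6,7,8-hexahydronaphthalen-2(3H)-one (C7 epimers)
Conditions: LiN(iPr)2, THF, −78 °C; acetone, −78 °C; AcOH quench at −78 °C
Reagents that add atoms: acetone, CC(C)=O
Why: Kinetic deprotonation at C7, the only α-CH2 of the C8 ketone, gives the cross-conjugated enolate, which undergoes aldol addition to acetone; the cold acidic quench prevents retro-aldol, and the C7 configuration is lost in the next step.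

Step 14
Reactants: 16 (4aR,5R,6R)-6-(tert-butyldimethylsilyloxy)-3-(2-hydroxypropan-2-yl)-1-(methoxymethoxy)-4a,5-dimethyl-4,4a,5,6,7,8-hexahydronaphthalen-2(3H)-one (C7 epimers)
Product: 18 (4aR,5R,6R)-6-(tert-butyldimethylsilyloxy)-1-(methoxymethoxy)-4a,5-dimethyl-3-(propan-2-ylidene)-4,4a,5,6,7,8-hexahydronaphthalen-2(3H)-one, via mesylate 17 (not isolated)
Conditions: MsCl, Et3N, CH2Cl2, 0 °C; then DBU, rt
Reagents that add atoms: none
Why: Mesylation of the tertiary aldol and E1cB elimination through the C7 enolate give the conjugated, tetrasubstituted C7=C11 isopropylidene under basic conditions that spare the MOM and TBS groups.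

Step 15
Reactants: 18 (4aR,5R,6R)-6-(tert-butyldimethylsilyloxy)-1-(methoxymethoxy)-4a,5-dimethyl-3-(propan-2-ylidene)-4,4a,5,6,7,8-hexahydronaphthalen-2(3H)-one
Product: 19 (4aR,5R,6R)-6-hydroxy-1-(methoxymethoxy)-4a,5-dimethyl-3-(propan-2-ylidene)-4,4a,5,6,7,8-hexahydronaphthalen-2(3H)-one
Conditions: TBAF, THF, rt; aq. NH4Cl
Reagents that add atoms: none
Why: Fluoride cleaves the secondary silyl ether at C3 with retention, while the MOM enol ether and the cross-conjugated dienone are inert to fluoride.

Step 16
Reactants: 20 4-methylfuran-2(5H)-one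
Product: 22 4-methoxybenzyl (Z)-4-hydroxy-3-methylbut-2-enoate, via potassium salt 21 (not isolated)
Conditions: KOH (1.0 equiv), H2O–MeOH, rt; evaporate to dryness; PMBCl, DMF, rt; used crude
Reagents that add atoms: potassium hydroxide, [K+].[OH-]; 4-methoxybenzyl chloride, COc1ccc(CCl)cc1
Why: Saponification opens the butenolide to a carboxylate whose Z geometry is fixed by the former ring, and carboxylate SN2 alkylation gives the ester without ever passing through the free hydroxy acid, which would relactonise.

Step 17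
Reactants: 22 4-methoxybenzyl (Z)-4-hydroxy-3-methylbut-2-enoate; 23 angelic acid, (Z)-2-methylbut-2-enoic acid
Product: 24 4-methoxybenzyl (2Z)-3-methyl-4-{[(2Z)-2-methylbut-2-enoyl]oxy}but-2-enoate
Conditions: PPh3, DIAD, THF, 0 °C → rt
Reagents that add atoms: none
Why: Mitsunobu esterification: the angelate anion displaces the activated primary allylic alcohol (SN2), so angelic acid is never activated as an acyl donor and has no path to the tiglate isomer.

Step 18
Reactants: 24 4-methoxybenzyl (2Z)-3-methyl-4-{[(2Z)-2-methylbut-2-enoyl]oxy}but-2-enoate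
Product: 25 (2Z)-3-methyl-4-{[(2Z)-2-methylbut-2-enoyl]oxy}but-2-enoic acid
Conditions: TFA, anisole, CH2Cl2, 0 °C
Reagents that add atoms: none
Why: Acidolysis of the PMB ester proceeds through the stabilised 4-methoxybenzyl cation, which anisole traps; the alkyl and allylic esters and both Z alkenes are unaffected by brief cold acid.

Step 19
Reactants: 19 (4aR,5R,6R)-6-hydroxy-1-(methoxymethoxy)-4a,5-dimethyl-3-(propan-2-ylidene)-4,4a,5,6,7,8-hexahydronaphthalen-2(3H)-one; 25 (2Z)-3-methyl-4-{[(2Z)-2-methylbut-2-enoyl]oxy}but-2-enoic acid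
Product: 27 (3R,4R,5R)-9-O-methoxymethyl ether of the target, via mixed anhydride 26 (not isolated)
Conditions: 25, 2,4,6-trichlorobenzoyl chloride, Et3N, toluene, rt; then 19, DMAP, toluene, rt
Reagents that add atoms: none
Why: Yamaguchi esterification through the mixed anhydride acylates the equatorial C3 hydroxyl with retention at C3; O9 is masked, so only one hydroxyl can react.

Step 20
Reactants: 27 (3R,4R,5R)-9-O-methoxymethyl ether of the target
Product: 28 CNP0228871.1, (3R,4R,5R)-9-hydroxy-8-oxoeremophila-7(11),9-dien-3-yl (2Z)-3-methyl-4-{[(2Z)-2-methylbut-2-enoyl]oxy}but-2-enoate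
Conditions: TFA, CH2Cl2, 0 °C; aq. NaHCO3 work-up
Reagents that add atoms: none
Why: Acid cleavage of the acetal-type MOM ether is easy because the diosphenol oxygen is a phenol-like leaving group; the three esters, the Z alkenes and the dienone should tolerate brief cold TFA.

**Compound list**

1 | 4-[(tert-butyldimethylsilyl)oxy]cyclohexan-1-one | O=C1CCC(O[Si](C)(C)C(C)(C)C)CC1 | starting material
2 | (R)-tert-butyldimethyl{[4-(trimethylsilyloxy)cyclohex-3-en-1-yl]oxy}silane | C[Si](C)(C)OC1=CC[C@H](O[Si](C)(C)C(C)(C)C)CC1 | intermediate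
3 | (R)-4-[(tert-butyldimethylsilyl)oxy]cyclohex-2-en-1-one | O=C1CC[C@@H](O[Si](C)(C)C(C)(C)C)C=C1 | intermediate
4 | (R)-4-[(tert-butyldimethylsilyl)oxy]-2-iodocyclohex-2-en-1-one | O=C1CC[C@@H](O[Si](C)(C)C(C)(C)C)C=C1I | intermediate
5 | (R)-4-[(tert-butyldimethylsilyl)oxy]-2-methylcyclohex-2-en-1-one | CC1=C[C@H](O[Si](C)(C)C(C)(C)C)CCC1=O | intermediate
6 | lithium (3R,4R)-4-[(tert-butyldimethylsilyl)oxy]-2,3-dimethylcyclohex-1-en-1-olate | [Li]OC1=C(C)[C@@H](C)[C@H](O[Si](C)(C)C(C)(C)C)CC1 | intermediate (not isolated)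
7 | (2R,3R,4R)-2-allyl-4-[(tert-butyldimethylsilyl)oxy]-2,3-dimethylcyclohexan-1-one (OTBS trans to C4-Me; C4-Me cis to C5-Me) | C=CC[C@]1(C)[C@@H](C)[C@H](O[Si](C)(C)C(C)(C)C)CCC1=O | intermediate
8 | tert-butyl{[(1R,2R,3R)-3-allyl-2,3-dimethyl-4-methylidenecyclohexyl]oxy}dimethylsilane | C=CC[C@]1(C)[C@@H](C)[C@H](O[Si](C)(C)C(C)(C)C)CCC1=C | intermediate
9 | 3-[5-(tert-butyldimethylsilyloxy)-2-(hydroxymethyl)-1,6-dimethylcyclohexyl]propan-1-ol; C3, C4, C5 as in 7, both C10 epimers | OCCC[C@]1(C)[C@@H](C)[C@H](O[Si](C)(C)C(C)(C)C)CCC1CO | intermediate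
10 | 3-[2-carboxy-5-(tert-butyldimethylsilyloxy)-1,6-dimethylcyclohexyl]propanoic acid; C3, C4, C5 as in 7, both C10 epimers | OC(=O)CC[C@]1(C)[C@@H](C)[C@H](O[Si](C)(C)C(C)(C)C)CCC1C(=O)O | intermediate
11 | methyl 4-(tert-butyldimethylsilyloxy)-2-(3-methoxy-3-oxopropyl)-2,3-dimethylcyclohexane-1-carboxylate; C3, C4, C5 as in 7, both C10 epimers | COC(=O)CC[C@]1(C)[C@@H](C)[C@H](O[Si](C)(C)C(C)(C)C)CCC1C(=O)OC | intermediate
12 | tert-butyl{[1,8a-dimethyl-5,6-bis(trimethylsilyloxy)-1,2,3,4,4a,7,8,8a-octahydronaphthalen-2-yl]oxy}dimethylsilane; C3, C4, C5 as in 7, both C10 epimers | C[C@H]1[C@H](O[Si](C)(C)C(C)(C)C)CCC2C(O[Si](C)(C)C)=C(O[Si](C)(C)C)CC[C@]12C | intermediate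
13 | acyloin, drawn as the 9-hydroxy-8-ketone tautomer (C9 and C10 undefined) | C[C@H]1[C@H](O[Si](C)(C)C(C)(C)C)CCC2C(O)C(=O)CC[C@]12C | intermediate (not isolated)
14 | (4aR,5R,6R)-6-(tert-butyldimethylsilyloxy)-1-hydroxy-4a,5-dimethyl-4,4a,5,6,7,8-hexahydronaphthalen-2(3H)-one | C[C@H]1[C@H](O[Si](C)(C)C(C)(C)C)CCC2=C(O)C(=O)CC[C@]12C | intermediate
15 | (4aR,5R,6R)-6-(tert-butyldimethylsilyloxy)-1-(methoxymethoxy)-4a,5-dimethyl-4,4a,5,6,7,8-hexahydronaphthalen-2(3H)-one | C[C@H]1[C@H](O[Si](C)(C)C(C)(C)C)CCC2=C(OCOC)C(=O)CC[C@]12C | intermediate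
16 | (4aR,5R,6R)-6-(tert-butyldimethylsilyloxy)-3-(2-hydroxypropan-2-yl)-1-(methoxymethoxy)-4a,5-dimethyl-4,4a,5,6,7,8-hexahydronaphthalen-2(3H)-one, C7 epimers | C[C@H]1[C@H](O[Si](C)(C)C(C)(C)C)CCC2=C(OCOC)C(=O)C(C(C)(C)O)C[C@]12C | intermediate
17 | methanesulfonate of the tertiary alcohol of 16 | C[C@H]1[C@H](O[Si](C)(C)C(C)(C)C)CCC2=C(OCOC)C(=O)C(C(C)(C)OS(C)(=O)=O)C[C@]12C | intermediate (not isolated)
18 | (4aR,5R,6R)-6-(tert-butyldimethylsilyloxy)-1-(methoxymethoxy)-4a,5-dimethyl-3-(propan-2-ylidene)-4,4a,5,6,7,8-hexahydronaphthalen-2(3H)-one | C[C@H]1[C@H](O[Si](C)(C)C(C)(C)C)CCC2=C(OCOC)C(=O)C(=C(C)C)C[C@]12C | intermediate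
19 | (4aR,5R,6R)-6-hydroxy-1-(methoxymethoxy)-4a,5-dimethyl-3-(propan-2-ylidene)-4,4a,5,6,7,8-hexahydronaphthalen-2(3H)-one | C[C@H]1[C@H](O)CCC2=C(OCOC)C(=O)C(=C(C)C)C[C@]12C | intermediate
20 | 4-methylfuran-2(5H)-one | CC1=CC(=O)OC1 | starting material
21 | potassium (Z)-4-hydroxy-3-methylbut-2-enoate | OC/C(C)=C\C(=O)[O-].[K+] | intermediate (not isolated)
22 | 4-methoxybenzyl (Z)-4-hydroxy-3-methylbut-2-enoate | OC/C(C)=C\C(=O)OCc1ccc(OC)cc1 | intermediate
23 | angelic acid, (Z)-2-methylbut-2-enoic acid | C/C=C(/C)C(=O)O | starting material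
24 | 4-methoxybenzyl (2Z)-3-methyl-4-{[(2Z)-2-methylbut-2-enoyl]oxy}but-2-enoate | C/C=C(/C)C(=O)OC/C(C)=C\C(=O)OCc1ccc(OC)cc1 | intermediate
25 | (2Z)-3-methyl-4-{[(2Z)-2-methylbut-2-enoyl]oxy}but-2-enoic acid | C/C=C(/C)C(=O)OC/C(C)=C\C(=O)O | intermediate
26 | mixed anhydride of 25 with 2,4,6-trichlorobenzoic acid | C/C=C(/C)C(=O)OC/C(C)=C\C(=O)OC(=O)c1c(Cl)cc(Cl)cc1Cl | intermediate (not isolated)
27 | 9-O-methoxymethyl ether of the target, (3R,4R,5R) | C/C=C(/C)C(=O)OC/C(C)=C\C(=O)O[C@@H]1CCC2=C(OCOC)C(=O)C(=C(C)C)C[C@]2(C)[C@H]1C | intermediate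
28 | CNP0228871.1, (3R,4R,5R)-9-hydroxy-8-oxoeremophila-7(11),9-dien-3-yl (2Z)-3-methyl-4-{[(2Z)-2-methylbut-2-enoyl]oxy}but-2-enoate | C/C=C(/C)C(=O)OC/C(C)=C\C(=O)O[C@@H]1CCC2=C(O)C(=O)C(=C(C)C)C[C@]2(C)[C@H]1C | target

**Totals**

Total step count: 20. Longest linear sequence: 17 steps (steps 1–15, 19 and 20); steps 16–18 build the side-chain acid in parallel.

**Steps most likely to fail**

Step 10 (acyloin coupling). Methoxide-driven Dieckmann closure to five-membered β-keto esters, or simple reduction of the hindered C9 ester, may outrun the reductive coupling if the sodium surface passivates or the silyl trap is consumed. The fallback keeps the C8–C9 bond formation reductive but moves it to the aldehyde level. It sets out from diol 9: Swern oxidation gives the dialdehyde 3-[5-(tert-butyldimethylsilyloxy)-2-formyl-1,6-dimethylcyclohexyl]propanal F2; SmI2 in THF effects intramolecular pinacol coupling to the 8,9-diol F3; double oxidation with DMSO–trifluoroacetic anhydride and Et3N gives the 8,9-dione, which enolises, and the route is rejoined at diosphenol 14.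

Step 5 (cuprate addition and allylation). The face of the enolate that is anti to the C4 methyl is also the face of the 1,3-related axial C3 silyloxy group, so alkylation through the ring-flipped enolate may compete and erode the C5 configuration; O-allylation and enolate equilibration are minor channels. The fallback replaces the substrate-controlled SN2 alkylation by a ligand-controlled one. It sets out from enone 5: after the same cuprate addition the enolate is trapped on oxygen with allyl chloroformate to give allyl (3R,4R)-4-(tert-butyldimethylsilyloxy)-2,3-dimethylcyclohex-1-en-1-yl carbonate F1; Pd2(dba)3 with (S)-t-BuPHOX then brings about decarboxylative allylic alkylation (Tsuji–Trost type) within the coordination sphere of palladium, where the ligand reinforces the desired enolate face, and the route is rejoined at ketone 7.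

Step 19 (esterification). Acylation of the hindered C3 hydroxyl may be slow enough for the activated acid to drift, by Z to E isomerisation of either enoate through reversible DMAP addition or by loss of the allylic angelate. The fallback assembles the side chain on the core so that the angelate is introduced last and without acyl activation. It sets out from alcohol 19, salt 21 and acid 23: 21 is silylated on both oxygens (TBSCl, imidazole, DMF) to the bis-silyl derivative F4, whose silyl ester is cleaved (K2CO3, aqueous MeOH) to (Z)-4-(tert-butyldimethylsilyloxy)-3-methylbut-2-enoic acid F5; carbodiimide coupling of F5 with 19 (EDC·HCl, DMAP) gives the silyloxy ester F6; TBAF buffered with AcOH frees the allylic alcohol F7, which is esterified at once with angelic acid 23 under Mitsunobu conditions (PPh3, DIAD), and the route is rejoined at 27.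

Further compounds
F1 | step 5 | allyl (3R,4R)-4-(tert-butyldimethylsilyloxy)-2,3-dimethylcyclohex-1-en-1-yl carbonate | C=CCOC(=O)OC1=C(C)[C@@H](C)[C@H](O[Si](C)(C)C(C)(C)C)CC1
F2 | step 10 | 3-[5-(tert-butyldimethylsilyloxy)-2-formyl-1,6-dimethylcyclohexyl]propanal (C10 epimers) | O=CCC[C@]1(C)[C@@H](C)[C@H](O[Si](C)(C)C(C)(C)C)CCC1C=O
F3 | step 10 | 6-(tert-butyldimethylsilyloxy)-4a,5-dimethyldecahydronaphthalene-1,2-diol (8,9-diol in target numbering) | C[C@H]1[C@H](O[Si](C)(C)C(C)(C)C)CCC2C(O)C(O)CC[C@]12C
F4 | step 19 | tert-butyldimethylsilyl (Z)-4-(tert-butyldimethylsilyloxy)-3-methylbut-2-enoate | CC(C)(C)[Si](C)(C)OC/C(C)=C\C(=O)O[Si](C)(C)C(C)(C)C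
F5 | step 19 | (Z)-4-(tert-butyldimethylsilyloxy)-3-methylbut-2-enoic acid | CC(C)(C)[Si](C)(C)OC/C(C)=C\C(=O)O
F6 | step 19 | C3 (Z)-4-(tert-butyldimethylsilyloxy)-3-methylbut-2-enoate of 19 | CC(C)(C)[Si](C)(C)OC/C(C)=C\C(=O)O[C@@H]1CCC2=C(OCOC)C(=O)C(=C(C)C)C[C@]2(C)[C@H]1C
F7 | step 19 | C3 (Z)-4-hydroxy-3-methylbut-2-enoate of 19 | OC/C(C)=C\C(=O)O[C@@H]1CCC2=C(OCOC)C(=O)C(=C(C)C)C[C@]2(C)[C@H]1C
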